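A small charge of starting material, 0.10 M, goes into each of four flasks that differ in temperature, and before I ask what each flask holds I ask whether it has reached its end by 5.0 h.

| flask | starting material | partner | protic impurity | temperature | remark | time |
|---|---|---|---|---|---|---|
| north | 0.10 M | 0.18 M | 0.050 M | −35 °C | run made earlier |  |
| south | 0.10 M | 0.18 M | 0.20 M | 15 °C | run made earlier |  |
| south-east | 0.20 M | 0.18 M | 0.10 M | −35 °C | run made earlier |  |
| oak | 0.10 M | 0.180 M | 0.100 M | 0 °C |  | 5.0 h |
| birch | 0.10 M | 0.180 M | 0.100 M | 60 °C |  | 5.0 h |
| elm | 0.10 M | 0.180 M | 0.100 M | 30 °C |  | 5.0 h |
| maple | 0.10 M | 0.180 M | 0.100 M | −30 °C |  | 5.0 h |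

- north (time / h: target / %, side product A / %): 1.00: 4, 0; 4.00: 0, 0; 6.00: 0, 2; 8.00: 1, 0; 15.0: 3, 3; 25.0: 2, 0
- south (time / min: target / %, side product A / %): 15.0: 29, 11; 30.0: 42, 20; 40.0: 49, 22; 80.0: 52, 25; 120: 52, 24
- south-east (time / h: target / %, side product A / %): 2.00: 4, 1; 6.00: 1, 2; 12.0: 1, 0; 15.0: 2, 3; 25.0: 3, 0

(standard deviation of a reading: 2 percentage points)



* the flask with the highest share of target in all that became target or side product A or side product B ("all alike" if they lie within 1.5 percentage points) (oak / birch / elm / maple / all alike)
* share of target in all that became target or side product A or side product B, oak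
* share of target in all that became target or side product A or side product B, birch
* share of target in all that became target or side product A or side product B, elm
* share of target in all that became target or side product A or side product B, maple

The south run is the one that moves: target is read at 29% at 15.0 min and levels off in the readings at about 52%. Taken as a first-order loss, that gives 3.26 /h, and so a consumption clock, the half-life of starting material, of 12.7 min at 15 °C. The north run at −35 °C shows target 2% and side product A 0% at 25.0 h, so I allow two standard deviations of scatter and bound its rate by 0.00240 /h, which makes the activation energy at least 82.3 kJ/mol.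

With that energy my ladder runs from fast to slow. Elm's clock is at most 2.33 min, and birch, hotter than elm, sits below that rung, so on my reckoning both clocks are far shorter than 5.0 h. Oak's clock is at least 1.40 h, which leaves at least 8.41% of its starting material. Maple's clock is at least 123 h, so it consumes at most 2.78%, and I read its selectivity, the share of target, as that of the opening of a reaction and not as an end share.

The forecast names maple highest, with oak 60%, birch 55%, elm 58% and maple 63%, holding that “its small product share should still follow the selectivity”.

The flasks give oak 57.5%, birch 46.1%, elm 50.6% and maple 94.4%, so maple stands highest.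

    partner + intermediate A → side product A (k = 0.200 /M/min, Ea = 67.0 kJ/mol)
    starting material → target (k = 0.00420 /min, Ea = 86.0 kJ/mol)
    starting material → intermediate A (k = 0.00330 /min, Ea = 91.0 kJ/mol)
    intermediate B → side product B (k = 0.0270 /min, Ea = 92.0 kJ/mol)
    partner + intermediate A → intermediate B (k = 0.260 /M/min, Ea = 48.0 kJ/mol)
    2 starting material → self-condensation product (k = 2.90 × 10⁻⁵ /M/min, Ea = 85.0 kJ/mol)
    partner + protic impurity → quenched reagent (k = 0.0300 /M/min, Ea = 48.0 kJ/mol)
    (constants at 0 °C)

Maple's clock is longer than the asked time, and at 5.0 h maple holds 98% of its starting material, with target 1.17%, side product A 0.0650%, side product B 0% and intermediate B 0.233%. At 50.0 h maple's share stands at 82.8%. The same clock on elm puts starting material under 2 per cent of its charge by 0.219 h, and elm gets there at 0.185 h.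

The readings come from a simulation from invented constants.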